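(Readings and results stem from a simulated flask for an exercise; the scatter is artificial.)

Of the D charged to the maple flask, a reading finds 72% left after 40.0 s. E turns D into X, and Q stands beside them.

all flasks: D 0.020 M; Q 9.6 µM
- maple: E 2 µM; the very flask that is asked about, followed so far
- flask: E 2.0 µM

- maple (time / s: X / %, D / %): 10.0: 5, 92; 12.0: 12, 93; 25.0: 18, 79; 40.0: 24, 72

(standard deviation of a reading: 1.5 percentage points)

- no earlier run changes the charge of E; that part of a forecast is a guess

1. apparent order in E when 50% of the D are converted (percent change of the rate of making X for one percent more E charged)
2. factor on the rate of making X when 50% of the D are converted if E is charged twice over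

I carry one number: k, the share of the remaining D that goes per unit time, taken as steady (pseudo-first-order). Integrating the rate kD gives D falling as exp(−kt), so a reading at one time yields k. The leftover D gives 0.00821 s⁻¹. The X formed, counted as D gone, gives 0.00686 s⁻¹, which is lower. So one reading may cheat, or D may be hiding somewhere. The two readings fall 4 percentage points short of the charge, but the E charged amounts to 0.0100% of the D, so D bound to E cannot fill that gap. The scatter of such a sum is 2.1 points, so I blame scatter and take the mean, 0.00754 s⁻¹, as a reading.

From k, I reckon that the flask reaches 50% conversion at 1.53 min and makes X there at 0.00452 M min⁻¹. No run changes E, so I guess that k follows the E charged, which gives an order of one and a factor of two. By that conversion each E charged has put through 5000 D on average, and the readings up to 40.0 s, with their scatter, do not tell me whether E wears out with use.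

The forecast gives 1.05 and 2.1, above my figures, with this among its grounds: “Enzyme decay would also push the order slightly above 1”.

The flask gives an order of 1.3 and a factor of 2.32.

    D + E → X + E, rate k1*[D]*[E]/(1 + ([D]/Km1) + ([X]/Kp1)) (42.8 mM, 31.2 mM, k = 10400 L mol⁻¹ s⁻¹)
    D + E → Z (k = 17.0 L mol⁻¹ min⁻¹)
    E + Q ⇌ L, settled at all times (K = 63000 L mol⁻¹)

The flask reaches 50% conversion at 1.49 min, against my 1.53 min, yet it makes X at 0.00407 M min⁻¹ there, slower than my 0.00452 M min⁻¹. E does wear out: by 2.00 min, later than that moment, the passing of D + E into Z has taken 24.4% of the E charged. Doubling E cuts the D each E charged puts through on average from 5000 to 2500, and this wear is the largest single effect on the order. In the run without that step, the order falls from 1.3 to 1.0.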